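**Plan**
Retrosynthesis: C7=C8 is cut first (aldol condensation), giving aldehyde 19 and bromocyclopentenone 13. The ring bond C11–C12 is cut next, unfolding the ring into the open-chain 1-bromoalk-1-yn-3-one 12. C9–C10 (acetylide plus Weinreb amide) and C14=C15 (Wittig) then lead back to the C5 hemiester 1.
Enabling feature: in ring C8–C9–C10–C11–C12, C12 lies β to the C9 carbonyl and 1,5 to C11, and C10(Br)=C11H is what a bromoalkyne becomes after a 1,2-bromine shift. The C12–H bond of an open-chain silyl ether can therefore become the C11–C12 bond by vinylidene C–H insertion, which makes the ring, the fully substituted carbinol and the bromoenone together.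
Forward: 1 supplies C8, C9 and C12–C14; a Z-Wittig reaction adds C15–C20; an acetylide adds C10–C11; bromination and ring closure (step 7, the only ring) follow. The C1–C7 chain is joined by aldol addition and dehydration, and desilylation ends the route.
Stereochemistry: C12 is the stereocentre of the (R)-hemiester 1, carried unchanged to 12 and into the ring with retention. 14Z and 5Z come from Wittig reactions of non-stabilised ylides; 7E comes from the elimination in step 12.

Key step: step 7

Remark: atoms are numbered as in prostanoids (C1 = ester carbon, C8–C12 = ring, C20 = chain end); hemiester 1 is assumed to be purchasable as the known statin side-chain building block.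

**Step 1**
Reactants: 1 (3R)-3-[(tert-butyldimethylsilyl)oxy]-5-methoxy-5-oxopentanoic acid
Product: 3 (4S)-4-[(tert-butyldimethylsilyl)oxy]oxan-2-one, via hydroxy acid 2 (not isolated)
Conditions: LiBH4, THF, 0 °C to rt; aq. HCl; then TsOH (cat.), CH2Cl2, rt
Reagents that add atoms: none
Why: Chemoselective borohydride reduction, in which LiBH4 reduces the methyl ester while the lithium carboxylate is inert, followed by acid-catalysed lactonisation of the δ-hydroxy acid; the silyloxy stereocentre is untouched (its descriptor changes from R to S only because the ranking of the two arms is inverted).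

**Step 2**
Reactants: 3 (4S)-4-[(tert-butyldimethylsilyl)oxy]oxan-2-one
Product: 4 (3S)-3-[(tert-butyldimethylsilyl)oxy]-5-hydroxy-N-methoxy-N-methylpentanamide
Conditions: Me(MeO)NH·HCl, Me3Al, CH2Cl2, 0 °C to rt; aq. HCl work-up; used promptly
Reagents that add atoms: N,O-dimethylhydroxylamine hydrochloride, CNOC.Cl
Why: Weinreb amide synthesis by aluminium-amide aminolysis of a lactone, which opens the ring at the acyl carbon and frees the primary alcohol without involving the stereocentre.

**Step 3**
Reactants: 4 (3S)-3-[(tert-butyldimethylsilyl)oxy]-5-hydroxy-N-methoxy-N-methylpentanamide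
Product: 5 (3S)-3-[(tert-butyldimethylsilyl)oxy]-N-methoxy-N-methyl-5-oxopentanamide
Conditions: Dess–Martin periodinane, pyridine, CH2Cl2, 0 °C to rt
Reagents that add atoms: none
Why: Dess–Martin oxidation of the primary alcohol to the aldehyde under buffered, non-basic conditions that should not provoke β-elimination of the silyloxy group.

**Step 4**
Reactants: 5 (3S)-3-[(tert-butyldimethylsilyl)oxy]-N-methoxy-N-methyl-5-oxopentanamide; 6 hexyltriphenylphosphonium bromide
Product: 8 (3S,5Z)-3-[(tert-butyldimethylsilyl)oxy]-N-methoxy-N-methylundec-5-enamide, via hexylidenetriphenylphosphorane 7 (not isolated)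
Conditions: 6, NaN(SiMe3)2, THF, 0 °C; then 5, −78 °C to rt
Reagents that add atoms: none
Why: Wittig olefination with a non-stabilised ylide under lithium-free conditions is kinetically Z-selective, the aldehyde reacts far faster than the Weinreb amide, and the low temperature should suppress β-elimination of silanolate.

**Step 5**
Reactants: 8 (3S,5Z)-3-[(tert-butyldimethylsilyl)oxy]-N-methoxy-N-methylundec-5-enamide; 9 ethynyltrimethylsilane
Product: 11 (5S,7Z)-5-[(tert-butyldimethylsilyl)oxy]-1-(trimethylsilyl)tridec-7-en-1-yn-3-one, via lithium (trimethylsilyl)acetylide 10 (not isolated)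
Conditions: 9, n-BuLi, THF, −78 °C; then 8, −78 to 0 °C; aq. NH4Cl
Reagents that add atoms: none
Why: Acylation of an alkynyllithium by a Weinreb amide stops at the ketone because the chelated tetrahedral intermediate survives until the quench.

**Step 6**
Reactants: 11 (5S,7Z)-5-[(tert-butyldimethylsilyl)oxy]-1-(trimethylsilyl)tridec-7-en-1-yn-3-one
Product: 12 (5S,7Z)-1-bromo-5-[(tert-butyldimethylsilyl)oxy]tridec-7-en-1-yn-3-one
Conditions: N-bromosuccinimide, AgNO3 (cat.), acetone, rt, dark
Reagents that add atoms: N-bromosuccinimide, O=C1CCC(=O)N1Br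
Why: Silver-catalysed desilylative bromination, in which AgNO3 turns the alkynylsilane into a silver acetylide that N-bromosuccinimide brominates, while the isolated Z-alkene and the silyl ether should be inert under these neutral conditions.

**Step 7**
Reactants: 12 (5S,7Z)-1-bromo-5-[(tert-butyldimethylsilyl)oxy]tridec-7-en-1-yn-3-one
Product: 13 (4S)-2-bromo-4-[(tert-butyldimethylsilyl)oxy]-4-[(2Z)-oct-2-en-1-yl]cyclopent-2-en-1-one
Conditions: (BrettPhos)AuNTf2 (5 mol %; BrettPhos = 2-(dicyclohexylphosphino)-3,6-dimethoxy-2',4',6'-triisopropylbiphenyl), ClCH2CH2Cl, 60 °C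
Reagents that add atoms: none
Why: Proposed new method: the cationic monovalent gold centre binds the bromoalkyne of 12 and triggers a 1,2-bromine shift to a gold bromovinylidene, whose terminal carbon (C11) inserts into the C12–H bond held 1,5 to it across C10–C9–C8, giving the 2-bromoenone directly and releasing the catalyst. The closest known reaction types are the gold-catalysed cycloisomerisation of 1-bromoalk-1-yn-3-ones to 2-bromocyclopent-2-enones by insertion into unactivated C(sp3)–H bonds, the thermal α-alkynone cyclisation, and the stereoretentive 1,5 C–H insertion of free alkylidene carbenes into oxygen-bearing methines; what is new is a gold vinylidene inserting into a silyloxy-substituted stereogenic methine with transfer of chirality. The single ring closes by a 1,5 carbene-type C–H insertion that forms C11–C12 and leaves the former alkyne carbons endocyclic as C10=C11. C12 should become fully substituted with retention, because the new C–C bond forms on the face from which the hydrogen departs, whether the insertion is concerted or a hydride shift followed by collapse of the tight oxocarbenium/vinylgold pair inside the five-membered array. The step needs 1,5 insertion over 1,6 insertion at allylic C13–H, and C–H insertion over attack by the ether oxygen or the C14=C15 alkene; the five-membered transition state, the hydridic C–H bond next to oxygen, and the bulk and low basicity of the tert-butyldimethylsilyl ether should secure this.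

**Step 8**
Reactants: 14 (4-carboxybutyl)triphenylphosphonium bromide; 15 [(tert-butyldimethylsilyl)oxy]acetaldehyde
Product: 17 (5Z)-7-[(tert-butyldimethylsilyl)oxy]hept-5-enoic acid, via ylide carboxylate 16 (not isolated)
Conditions: 14, NaN(SiMe3)2 (2.1 equiv), THF, 0 °C; then 15, −78 °C to rt; aq. HCl to pH 4
Reagents that add atoms: none
Why: Wittig olefination of the non-stabilised ylide carboxylate (the classical prostaglandin upper-chain reagent) with an aliphatic aldehyde gives the Z-alkene selectively.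

**Step 9**
Reactants: 17 (5Z)-7-[(tert-butyldimethylsilyl)oxy]hept-5-enoic acid
Product: 18 methyl (5Z)-7-hydroxyhept-5-enoate
Conditions: TsOH·H2O (cat.), MeOH, 40 °C
Reagents that add atoms: methanol, CO
Why: Fischer esterification and acid-catalysed methanolysis of the primary silyl ether take place in the same pot, and the isolated Z-alkene should not be isomerised by dilute acid.

**Step 10**
Reactants: 18 methyl (5Z)-7-hydroxyhept-5-enoate
Product: 19 methyl (5Z)-7-oxohept-5-enoate
Conditions: Dess–Martin periodinane, pyridine, CH2Cl2, 0 °C; used at once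
Reagents that add atoms: none
Why: Dess–Martin oxidation buffered with pyridine converts the Z-allylic alcohol into the Z-enal without the acid or base that would isomerise it to the E-enal.

**Step 11**
Reactants: 13 (4S)-2-bromo-4-[(tert-butyldimethylsilyl)oxy]-4-[(2Z)-oct-2-en-1-yl]cyclopent-2-en-1-one; 19 methyl (5Z)-7-oxohept-5-enoate
Product: 21 methyl (5Z)-7-[(5S)-3-bromo-5-[(tert-butyldimethylsilyl)oxy]-5-[(2Z)-oct-2-en-1-yl]-2-oxocyclopent-3-en-1-yl]-7-hydroxyhept-5-enoate (diastereomer mixture at C7 and C8), via lithium dienolate 20 (not isolated)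
Conditions: LiN(iPr)2, THF, −78 °C; then 19, −78 °C; aq. NH4Cl
Reagents that add atoms: none
Why: Aldol addition, in which kinetic deprotonation at C8 (the only enolisable position) gives a cross-conjugated dienolate that adds 1,2 to the enal, a tactic with precedent for 4-oxygenated 2-halocyclopentenones; loss of silanolate is disfavoured because it would give a cyclopentadienone, and the two new centres (C7, C8) form as a mixture that is removed in step 12 (left undefined in the SMILES).

**Step 12**
Reactants: 21 methyl (5Z)-7-[(5S)-3-bromo-5-[(tert-butyldimethylsilyl)oxy]-5-[(2Z)-oct-2-en-1-yl]-2-oxocyclopent-3-en-1-yl]-7-hydroxyhept-5-enoate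
Product: 23 methyl (5Z,7E)-7-[(2R)-4-bromo-2-[(tert-butyldimethylsilyl)oxy]-2-[(2Z)-oct-2-en-1-yl]-5-oxocyclopent-3-en-1-ylidene]hept-5-enoate, via allylic mesylate 22 (not isolated)
Conditions: MsCl, Et3N, CH2Cl2, −20 °C to rt
Reagents that add atoms: none
Why: Mesylation of the secondary allylic alcohol followed by E1cB elimination through the C8 enolate forms C7=C8, and the 7E isomer should be favoured because the dienyl chain then points away from the C9 carbonyl, as is general for 2-alkylidenecyclopentenones.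

**Step 13**
Reactants: 23 methyl (5Z,7E)-7-[(2R)-4-bromo-2-[(tert-butyldimethylsilyl)oxy]-2-[(2Z)-oct-2-en-1-yl]-5-oxocyclopent-3-en-1-ylidene]hept-5-enoate
Product: 24 methyl (5Z,7E)-7-[(2R)-4-bromo-2-hydroxy-2-[(2Z)-oct-2-en-1-yl]-5-oxocyclopent-3-en-1-ylidene]hept-5-enoate (bromovulone I)
Conditions: HF·pyridine, MeCN, 0 °C to rt
Reagents that add atoms: none
Why: Fluoride-mediated desilylation under mildly acidic conditions should cleave the tertiary silyl ether without exposing the base-sensitive cross-conjugated bromodienone, the methyl ester or the Z-alkenes to basic fluoride or alkoxide.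

**Compound list**
1 | (3R)-3-[(tert-butyldimethylsilyl)oxy]-5-methoxy-5-oxopentanoic acid | COC(=O)C[C@H](O[Si](C)(C)C(C)(C)C)CC(=O)O | starting material
2 | (3S)-3-[(tert-butyldimethylsilyl)oxy]-5-hydroxypentanoic acid | OCC[C@H](O[Si](C)(C)C(C)(C)C)CC(=O)O | intermediate
3 | (4S)-4-[(tert-butyldimethylsilyl)oxy]oxan-2-one | O=C1C[C@@H](O[Si](C)(C)C(C)(C)C)CCO1 | intermediate
4 | (3S)-3-[(tert-butyldimethylsilyl)oxy]-5-hydroxy-N-methoxy-N-methylpentanamide | CON(C)C(=O)C[C@@H](O[Si](C)(C)C(C)(C)C)CCO | intermediate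
5 | (3S)-3-[(tert-butyldimethylsilyl)oxy]-N-methoxy-N-methyl-5-oxopentanamide | CON(C)C(=O)C[C@@H](O[Si](C)(C)C(C)(C)C)CC=O | intermediate
6 | hexyltriphenylphosphonium bromide | CCCCCC[P+](c1ccccc1)(c1ccccc1)c1ccccc1.[Br-] | starting material
7 | hexylidenetriphenylphosphorane | CCCCCC=P(c1ccccc1)(c1ccccc1)c1ccccc1 | intermediate
8 | (3S,5Z)-3-[(tert-butyldimethylsilyl)oxy]-N-methoxy-N-methylundec-5-enamide | CCCCC/C=C\C[C@H](O[Si](C)(C)C(C)(C)C)CC(=O)N(C)OC | intermediate
9 | ethynyltrimethylsilane | C#C[Si](C)(C)C | starting material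
10 | lithium (trimethylsilyl)acetylide | [Li]C#C[Si](C)(C)C | intermediate
11 | (5S,7Z)-5-[(tert-butyldimethylsilyl)oxy]-1-(trimethylsilyl)tridec-7-en-1-yn-3-one | CCCCC/C=C\C[C@H](O[Si](C)(C)C(C)(C)C)CC(=O)C#C[Si](C)(C)C | intermediate
12 | (5S,7Z)-1-bromo-5-[(tert-butyldimethylsilyl)oxy]tridec-7-en-1-yn-3-one | CCCCC/C=C\C[C@H](O[Si](C)(C)C(C)(C)C)CC(=O)C#CBr | intermediate
13 | (4S)-2-bromo-4-[(tert-butyldimethylsilyl)oxy]-4-[(2Z)-oct-2-en-1-yl]cyclopent-2-en-1-one | CCCCC/C=C\C[C@@]1(O[Si](C)(C)C(C)(C)C)C=C(Br)C(=O)C1 | intermediate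
14 | (4-carboxybutyl)triphenylphosphonium bromide | OC(=O)CCCC[P+](c1ccccc1)(c1ccccc1)c1ccccc1.[Br-] | starting material
15 | [(tert-butyldimethylsilyl)oxy]acetaldehyde | O=CCO[Si](C)(C)C(C)(C)C | starting material
16 | sodium 5-(triphenylphosphoranylidene)pentanoate | [Na+].[O-]C(=O)CCCC=P(c1ccccc1)(c1ccccc1)c1ccccc1 | intermediate
17 | (5Z)-7-[(tert-butyldimethylsilyl)oxy]hept-5-enoic acid | OC(=O)CCC/C=C\CO[Si](C)(C)C(C)(C)C | intermediate
18 | methyl (5Z)-7-hydroxyhept-5-enoate | COC(=O)CCC/C=C\CO | intermediate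
19 | methyl (5Z)-7-oxohept-5-enoate | COC(=O)CCC/C=C\C=O | intermediate
20 | lithium dienolate of 13 (C8=C9 enolate, C12 unchanged) | CCCCC/C=C\C[C@@]1(O[Si](C)(C)C(C)(C)C)C=C(Br)C(O[Li])=C1 | intermediate
21 | methyl (5Z)-7-[(5S)-3-bromo-5-[(tert-butyldimethylsilyl)oxy]-5-[(2Z)-oct-2-en-1-yl]-2-oxocyclopent-3-en-1-yl]-7-hydroxyhept-5-enoate (mixture at C7 and C8) | CCCCC/C=C\C[C@@]1(O[Si](C)(C)C(C)(C)C)C=C(Br)C(=O)C1C(O)/C=C\CCCC(=O)OC | intermediate
22 | C7 methanesulfonate of 21 | CCCCC/C=C\C[C@@]1(O[Si](C)(C)C(C)(C)C)C=C(Br)C(=O)C1C(OS(C)(=O)=O)/C=C\CCCC(=O)OC | intermediate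
23 | methyl (5Z,7E)-7-[(2R)-4-bromo-2-[(tert-butyldimethylsilyl)oxy]-2-[(2Z)-oct-2-en-1-yl]-5-oxocyclopent-3-en-1-ylidene]hept-5-enoate | CCCCC/C=C\C[C@@]1(O[Si](C)(C)C(C)(C)C)C=C(Br)C(=O)/C1=C/C=C\CCCC(=O)OC | intermediate
24 | methyl (5Z,7E)-7-[(2R)-4-bromo-2-hydroxy-2-[(2Z)-oct-2-en-1-yl]-5-oxocyclopent-3-en-1-ylidene]hept-5-enoate (bromovulone I) | CCCCC/C=C\C[C@@]1(O)C=C(Br)C(=O)/C1=C/C=C\CCCC(=O)OC | target

**Count**
Total steps: 13. Longest linear sequence: 10 (steps 1–7 and 11–13); steps 8–10 make the aldehyde branch.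

**Steps most likely to fail**

1. Step 7 (Proposed new method). The insertion may proceed through a free oxocarbenium ion after hydride transfer, which would erode the configuration at C12 or lead to loss of the silyl group and collapse to a ketone. The ether oxygen may also attack the gold-activated alkyne in a six-membered mode, and the β-silyloxy ketone may eliminate silanol under the Lewis-acidic conditions. The fallback uses known chemistry and sets out from 11. Mild protodesilylation (Na2B4O7 in aqueous methanol) should give the terminal ynone (5S,7Z)-5-[(tert-butyldimethylsilyl)oxy]tridec-7-en-1-yn-3-one F1. Flash vacuum pyrolysis (about 600 °C, quartz tube, short contact time) then brings about the thermal α-alkynone cyclisation: an acetylene-to-vinylidene hydrogen shift followed by 1,5 C–H insertion of the free alkylidene carbene, a reaction type known to retain configuration. This should give (4S)-4-[(tert-butyldimethylsilyl)oxy]-4-[(2Z)-oct-2-en-1-yl]cyclopent-2-en-1-one F2. Nucleophilic epoxidation (tBuOOH, DBU), which is selective for the enone over the isolated alkene, should give the epoxy ketone (4S)-4-[(tert-butyldimethylsilyl)oxy]-4-[(2Z)-oct-2-en-1-yl]-6-oxabicyclo[3.1.0]hexan-2-one F3 (either epoxide face serves). MgBr2·OEt2 opens it at C10 to the bromohydrin (4S)-2-bromo-4-[(tert-butyldimethylsilyl)oxy]-3-hydroxy-4-[(2Z)-oct-2-en-1-yl]cyclopentan-1-one F4, which loses water on treatment with Et3N. The fallback comes back to the route at 13.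

2. Step 12. The elimination may give poor control of the C7=C8 geometry, and the 5Z alkene may isomerise through the allylic mesylate or the trienone product. The fallback sets out from 13 and forms the Z-alkene last. Enolate 20 is generated as in step 11 and added to 2,2-dimethoxyacetaldehyde to give the aldol (4S)-2-bromo-4-[(tert-butyldimethylsilyl)oxy]-5-(1-hydroxy-2,2-dimethoxyethyl)-4-[(2Z)-oct-2-en-1-yl]cyclopent-2-en-1-one F5. Its mesylate F6 (MsCl, Et3N) eliminates to the alkylidene acetal (4R,5E)-2-bromo-4-[(tert-butyldimethylsilyl)oxy]-5-(2,2-dimethoxyethylidene)-4-[(2Z)-oct-2-en-1-yl]cyclopent-2-en-1-one F7, in which no Z-alkene is at risk and the E isomer can be enriched by equilibration. Mild acid hydrolysis (wet acetone, acidic resin) frees the aldehyde (2E)-2-[(2R)-4-bromo-2-[(tert-butyldimethylsilyl)oxy]-2-[(2Z)-oct-2-en-1-yl]-5-oxocyclopent-3-en-1-ylidene]acetaldehyde F8. A Z-selective Wittig reaction with the numbered ylide 16 at −78 °C gives (5Z,7E)-7-[(2R)-4-bromo-2-[(tert-butyldimethylsilyl)oxy]-2-[(2Z)-oct-2-en-1-yl]-5-oxocyclopent-3-en-1-ylidene]hept-5-enoic acid F9. Esterification with Me3SiCHN2 in methanol/toluene comes back to the route at 23.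

3. Step 13. Cleavage of the hindered tertiary silyl ether may be slow, and forcing it may decompose or isomerise the trienone. The fallback sets out from 13 and removes the silyl group before the side chain is attached. HF·pyridine in MeCN on the robust bromoenone should give (4S)-2-bromo-4-hydroxy-4-[(2Z)-oct-2-en-1-yl]cyclopent-2-en-1-one F10. LiN(iPr)2 (2.1 equiv, THF, −78 °C) forms the dilithium alkoxide dienolate F11, which adds to 19 to give the diol methyl (5Z)-7-[(5S)-3-bromo-5-hydroxy-5-[(2Z)-oct-2-en-1-yl]-2-oxocyclopent-3-en-1-yl]-7-hydroxyhept-5-enoate F12. Mesylation of the secondary allylic hydroxyl alone (MsCl, Et3N, −40 °C; the tertiary alcohol is inert) gives the mesylate F13, and E1cB elimination comes back to the route at 24.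

**Further compounds**
F1 | step 7 | (5S,7Z)-5-[(tert-butyldimethylsilyl)oxy]tridec-7-en-1-yn-3-one | CCCCC/C=C\C[C@H](O[Si](C)(C)C(C)(C)C)CC(=O)C#C
F2 | step 7 | (4S)-4-[(tert-butyldimethylsilyl)oxy]-4-[(2Z)-oct-2-en-1-yl]cyclopent-2-en-1-one | CCCCC/C=C\C[C@@]1(O[Si](C)(C)C(C)(C)C)C=CC(=O)C1
F3 | step 7 | (4S)-4-[(tert-butyldimethylsilyl)oxy]-4-[(2Z)-oct-2-en-1-yl]-6-oxabicyclo[3.1.0]hexan-2-one (epoxide centres undefined) | CCCCC/C=C\C[C@@]1(O[Si](C)(C)C(C)(C)C)C2OC2C(=O)C1
F4 | step 7 | (4S)-2-bromo-4-[(tert-butyldimethylsilyl)oxy]-3-hydroxy-4-[(2Z)-oct-2-en-1-yl]cyclopentan-1-one (C2 and C3 undefined) | CCCCC/C=C\C[C@@]1(O[Si](C)(C)C(C)(C)C)C(O)C(Br)C(=O)C1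
F5 | step 12 | (4S)-2-bromo-4-[(tert-butyldimethylsilyl)oxy]-5-(1-hydroxy-2,2-dimethoxyethyl)-4-[(2Z)-oct-2-en-1-yl]cyclopent-2-en-1-one (mixture at the two new centres) | CCCCC/C=C\C[C@@]1(O[Si](C)(C)C(C)(C)C)C=C(Br)C(=O)C1C(O)C(OC)OC
F6 | step 12 | methanesulfonate of F5 | CCCCC/C=C\C[C@@]1(O[Si](C)(C)C(C)(C)C)C=C(Br)C(=O)C1C(OS(C)(=O)=O)C(OC)OC
F7 | step 12 | (4R,5E)-2-bromo-4-[(tert-butyldimethylsilyl)oxy]-5-(2,2-dimethoxyethylidene)-4-[(2Z)-oct-2-en-1-yl]cyclopent-2-en-1-one | CCCCC/C=C\C[C@@]1(O[Si](C)(C)C(C)(C)C)C=C(Br)C(=O)/C1=C/C(OC)OC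
F8 | step 12 | (2E)-2-[(2R)-4-bromo-2-[(tert-butyldimethylsilyl)oxy]-2-[(2Z)-oct-2-en-1-yl]-5-oxocyclopent-3-en-1-ylidene]acetaldehyde | CCCCC/C=C\C[C@@]1(O[Si](C)(C)C(C)(C)C)C=C(Br)C(=O)/C1=C/C=O
F9 | step 12 | (5Z,7E)-7-[(2R)-4-bromo-2-[(tert-butyldimethylsilyl)oxy]-2-[(2Z)-oct-2-en-1-yl]-5-oxocyclopent-3-en-1-ylidene]hept-5-enoic acid | CCCCC/C=C\C[C@@]1(O[Si](C)(C)C(C)(C)C)C=C(Br)C(=O)/C1=C/C=C\CCCC(=O)O
F10 | step 13 | (4S)-2-bromo-4-hydroxy-4-[(2Z)-oct-2-en-1-yl]cyclopent-2-en-1-one | CCCCC/C=C\C[C@@]1(O)C=C(Br)C(=O)C1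
F11 | step 13 | dilithium alkoxide dienolate of F10 | CCCCC/C=C\C[C@@]1(O[Li])C=C(Br)C(O[Li])=C1
F12 | step 13 | methyl (5Z)-7-[(5S)-3-bromo-5-hydroxy-5-[(2Z)-oct-2-en-1-yl]-2-oxocyclopent-3-en-1-yl]-7-hydroxyhept-5-enoate (mixture at C7 and C8) | CCCCC/C=C\C[C@@]1(O)C=C(Br)C(=O)C1C(O)/C=C\CCCC(=O)OC
F13 | step 13 | C7 methanesulfonate of F12 | CCCCC/C=C\C[C@@]1(O)C=C(Br)C(=O)C1C(OS(C)(=O)=O)/C=C\CCCC(=O)OC
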